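Tuesday's last reading was 27 % product with 3.6 equiv of reagent and Sunday's was 4 % with 0.45 equiv; from 4.00 h to 8.00 h Tuesday's readings moved 2 percentage points and Sunday's 1 point, against a scatter of 1.5 points.

| setting | Sunday's | Saturday's | Tuesday's | south-east | east | north-west | south |
|---|---|---|---|---|---|---|---|
| starting material | 20 mM | 20 mM | 20 mM | 20 mM | 20 mM | 20 mM | 20 mM |
| reagent | 0.45 equiv | 0.99 equiv | 3.6 equiv | 0.400 equiv | 0.800 equiv | 1.50 equiv | 3.00 equiv |
| catalyst | 0.2 mol% | 0.2 mol% | 0.2 mol% | 0.2 mol% | 0.2 mol% | 0.2 mol% | 0.2 mol% |
| remark | run made earlier | run made earlier | run made earlier |  |  |  |  |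
| time |  |  |  | 15 h | 15 h | 15 h | 15 h |

| run | time / h | product / % | starting material / % |
|---|---|---|---|
| Sunday's | 0.667 | 2 | 67 |
| Sunday's | 2.00 | 3 | 65 |
| Sunday's | 4.00 | 3 | 64 |
| Sunday's | 5.00 | 5 | 65 |
| Sunday's | 8.00 | 4 | 68 |
| Saturday's | 1.50 | 7 | 63 |
| Saturday's | 3.00 | 8 | 63 |
| Saturday's | 5.00 | 8 | 65 |
| Saturday's | 6.00 | 9 | 64 |
| Saturday's | 8.00 | 9 | 68 |
| Tuesday's | 0.667 | 19 | 55 |
| Tuesday's | 2.00 | 23 | 50 |
| Tuesday's | 4.00 | 25 | 50 |
| Tuesday's | 5.00 | 25 | 53 |
| Tuesday's | 8.00 | 27 | 54 |

(scatter of a reading: 1.5 percentage points)

- what may be going on: starting material + catalyst <-> catalyst + intermediate; reagent + catalyst + intermediate <-> catalyst + product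
- "hardly changes" means that all values lie within two and a half points (for a concentration: within two and a half percent of the largest)

1. amount of product at the end, in percent of the starting material charged for south-east, east, north-west, south, in this order
2. the shape of the row from first to last (rises all the way / falls, then rises / hardly changes / rises, then falls / falls all the way)

In the proposed steps, starting material goes reversibly to intermediate on the catalyst, and intermediate takes up reagent, reversibly, to give product. I therefore read the plateaus as balance and took 15 h, later than any reading, to be on the plateau too.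

Let P be product as a fraction of starting material charged and e the equivalents of reagent. I averaged P over each run's last 3 readings and formed the product ratio Q, which at balance, with starting material and intermediate in a fixed ratio, stays the same for any reagent charge at 20 mM of starting material:

Q = P / ((1 − P)(e − P))

Tuesday's mean 25.7 % gives Q = 0.103.

What would the opposite outcome need? For a row that hardly changes, the 4 values must lie within 2.5 points, so Q would have to sink as e grows. But Sunday's mean 4.00 % gives 0.102, and Saturday's mean 8.67 % gives 0.105.

So I solved for each flask, first dropping the P-squared term, then putting that answer P′ back in: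

P′ = Qe / (1 + Q(1 + e)): 3.61 %, 6.97 %, 12.3 %, 21.9 %

P = Q(1 − P′)(e − P′): 3.62 %, 7.02 %, 12.5 %, 22.4 %

My row spans 19 points, against the 2.5 points of that band.

The forecast gave 3.8 %, 7.4 %, 13 % and 23.4 %, so rises all the way, on the grounds that “K is constant, which supports the equilibrium picture”. Its south value is higher than mine by 1.00 point.

South ended at 21.7 % and south-east at 3.50 %, with 6.78 % and 12.0 % between them, so the row rises all the way.

    starting material + catalyst ⇌ catalyst + intermediate (K = 0.450, k = 130 M⁻¹ s⁻¹)
    reagent + catalyst + intermediate ⇌ catalyst + product (K = 16.0 M⁻¹, k = 230 M⁻² s⁻¹)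

South's product stood at 21.7 % at 150 h, as at 15.0 h. With south's 21.7 % put into Q(1 − P)(e − P), the Q from the readings returned 22.5 %; with south-east's 3.50 %, it returned 3.64 %.

The readings are calculated on assumed constants; scatter was added.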